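**Plan**
Numbering (daucane type): ring B is C1 (methyl-bearing fusion carbon), C2, C3, C4 (ester carbinol), C5 (fusion CH); ring A is C1, C5, C6 (CHOH), C7=C8 (methyl on C8), C9 (C=O), C10; β is the face of the C1 methyl, α the opposite face.
Retrosynthetic cuts: the aroyl–O4 and C4–isopropyl bonds (back to a C4 ketone), C6–O and C5–H (back to a C5=C6 alkene), the enone (back to a C8 ester and C9 silyl enol ether), then C7–C8 and C1–C10 of ring A.
Enabling feature: C1 is quaternary, belongs to both rings and sits on a ready-made ring B, and the C9 carbonyl lies two atoms away, so C8–C9–C10 can arrive as a 2-siloxyvinyl carbene and C7, C6, C5, C1 as the diene of a 2-vinylcyclopentene.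
Forward order: ring B is bought as 3-methylcyclopentenone and made into the vinyl diene; ring A closes in one flask (cyclopropanation forming C7–C8, then Cope shift forming C1–C10); ring A is then trimmed to the methyl enone and the aroyl group goes on last.
Stereochemistry: C1 from the chiral dirhodium carboxylate, relayed through the boat Cope transition state; C5 and C6 together from syn hydroboration anti to the C1 methyl; C4 from addition of the isopropyl nucleophile anti to the same methyl.

Key step: step 6

Remark on the chemistry: Rh2(S-PTAD)4, dirhodium tetrakis[(S)-(1-adamantyl)(phthalimido)acetate], is assumed to give the (1R,2S)-cyclopropane and hence (R)-C1; if the opposite sense is found, Rh2(R-PTAD)4 is used with no other change.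

**Step 1**
Reactants: 1 3-methylcyclopent-2-en-1-one
Product: 3 2-bromo-3-methylcyclopent-2-en-1-one, via dibromoketone 2 (not isolated)
Conditions: Br2, CH2Cl2, 0 °C; then Et3N, 0 → 23 °C
Reagents that add atoms: bromine, BrBr
Why: Bromine adds across the enone alkene and Et3N removes HBr from 2 by E1cB elimination (bromination–dehydrobromination), which places the halogen on the future C5.

**Step 2**
Reactants: 3 2-bromo-3-methylcyclopent-2-en-1-one
Product: 4 6-bromo-7-methyl-1,4-dioxaspiro[4.4]non-6-ene
Conditions: ethylene glycol, p-TsOH·H2O (cat.), benzene, reflux, Dean–Stark trap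
Reagents that add atoms: ethylene glycol, OCCO
Why: Acid-catalysed ketalisation with azeotropic removal of water is routine for 2-bromocycloalkenones, whose vinylic bromine keeps the alkene in place; the dioxolane masks the future C4 carbonyl and makes the diene electron-rich.

**Step 3**
Reactants: 4 6-bromo-7-methyl-1,4-dioxaspiro[4.4]non-6-ene; 5 tributyl(vinyl)stannane
Product: 6 7-methyl-6-vinyl-1,4-dioxaspiro[4.4]non-6-ene
Conditions: Pd(PPh3)4 (5 mol %), toluene, 110 °C
Reagents that add atoms: none
Why: Stille cross-coupling of the vinylic bromide with the vinylstannane under zerovalent palladium catalysis should give the 1,3-diene.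

**Step 4**
Reactants: 7 methyl acetoacetate
Product: 8 methyl 2-diazo-3-oxobutanoate
Conditions: 4-acetamidobenzenesulfonyl azide, Et3N, MeCN, 0 → 23 °C
Reagents that add atoms: 4-acetamidobenzenesulfonyl azide, CC(=O)Nc1ccc(cc1)S(=O)(=O)N=[N+]=[N-]
Why: Regitz diazo transfer from the sulfonyl azide to the enolate of the β-keto ester is the standard entry to 2-diazo-1,3-dicarbonyl compounds.

**Step 5**
Reactants: 8 methyl 2-diazo-3-oxobutanoate
Product: 9 methyl 3-(tert-butyldimethylsilyloxy)-2-diazobut-3-enoate
Conditions: t-BuMe2SiOTf, Et3N, CH2Cl2, 0 °C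
Reagents that add atoms: tert-butyldimethylsilyl trifluoromethanesulfonate, CC(C)(C)[Si](C)(C)OS(=O)(=O)C(F)(F)F
Why: Soft enolisation and O-silylation of the methyl ketone gives the 2-siloxyvinyl diazoacetate, the diazo group being inert to these conditions.

**Step 6**
Reactants: 6 7-methyl-6-vinyl-1,4-dioxaspiro[4.4]non-6-ene; 9 methyl 3-(tert-butyldimethylsilyloxy)-2-diazobut-3-enoate
Product: 11 (1R)-cycloadduct with C8 ester/C9 silyl enol ether/C5=C6 alkene/C4 ketal, via cis-divinylcyclopropane 10 (not isolated)
Conditions: Rh2(S-PTAD)4 (2 mol %), hexanes, −26 °C, 9 (1.5 equiv) added over 3 h; then 65 °C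
Reagents that add atoms: none
Why: The divalent rhodium carboxylate expels N2 from 9 to give a donor–acceptor vinylcarbenoid, which adds in a concerted, asynchronous way to the terminal CH2=CH of 6 (bonds C8–C7 and C8–C6) with the siloxyvinyl group cis to the cyclopentenyl group, giving 10. Warming then drives a Cope rearrangement through the boat transition state that the cyclopropane imposes, forming C10–C1 and breaking C8–C6; the closest known reaction type is the tandem cyclopropanation/Cope rearrangement (formal [4+3] cycloaddition) of 2-siloxyvinyl diazoacetates with vinylcycloalkenes. Ring A is closed by this [3,3] sigmatropic shift, a three-to-seven ring expansion of the cyclopropane, not by an end-on cyclisation. The only stereocentre that survives, C1, is set by transfer of the catalyst-controlled (1R,2S) configuration of the cyclopropane through the boat geometry. The step needs site selectivity (the monosubstituted vinyl group reacts, the tetrasubstituted ring alkene is too hindered), cis selectivity (inherent to donor–acceptor carbenoids, which place the ester trans to the alkene substituent) and enantioselectivity (ligand control); heating is included because the ring methyl must point at the cyclopropane CH2 in the boat and slows the shift.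

**Step 7**
Reactants: 11 (1R)-cycloadduct
Product: 13 (1R,5S,6S)-alcohol with 5α-H and 6α-OH, via alkylborane 12 (not isolated)
Conditions: BH3·SMe2, THF, 0 → 23 °C; then Me3NO·2H2O, 65 °C
Reagents that add atoms: trimethylamine N-oxide, C[N+](C)(C)[O-]; borane–dimethyl sulfide, C[S+](C)[BH3-] (its boron stays only in 12)
Why: Hydroboration–oxidation: borane should add syn to the electron-richer trisubstituted C5=C6 alkene with boron on the less substituted C6 and from the α face, anti to the axial C1 methyl on the neighbouring quaternary carbon (the bias known from steroidal 5-enes), so 5α-H and 6α-B are set together; the neutral amine-oxide oxidation replaces boron by OH with retention and spares the push–pull silyl enol ether, which is too electron-poor and hindered to be hydroborated.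

**Step 8**
Reactants: 13 (1R,5S,6S)-alcohol
Product: 14 C6 triisopropylsilyl ether
Conditions: i-Pr3SiOTf, 2,6-lutidine, CH2Cl2, −78 → 0 °C
Reagents that add atoms: triisopropylsilyl trifluoromethanesulfonate, CC(C)[Si](C(C)C)(C(C)C)OS(=O)(=O)C(F)(F)F
Why: Silylation of the secondary alcohol with a silyl triflate and a hindered pyridine base; the triisopropylsilyl group is chosen because it should survive fluoride at 0 °C, hot LiCl/DMSO and IBX, and is too bulky to migrate to the neighbouring C4 alkoxide in step 16.

**Step 9**
Reactants: 14 C6 triisopropylsilyl ether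
Product: 15 (1R,5S,6S)-C4 ketone
Conditions: pyridinium p-toluenesulfonate (cat.), acetone/H2O 10:1, 50 °C
Reagents that add atoms: water, O
Why: Mild acid-catalysed hydrolysis of the dioxolane; the silyl enol ether of a β-keto ester is a vinylogous silyl carbonate, protonated at carbon about as reluctantly as an aryl silyl ether, so it and the triisopropylsilyl ether should survive.

**Step 10**
Reactants: 15 (1R,5S,6S)-C4 ketone
Product: 16 (1R,4R,5S,6S)-tertiary alcohol with 4α-isopropyl and 4β-OH
Conditions: i-PrMgCl, CeCl3, THF, −78 → 0 °C; aq. NH4Cl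
Reagents that add atoms: isopropylmagnesium chloride, CC(C)[Mg]Cl
Why: 1,2-Addition of the CeCl3-activated Grignard reagent, which suppresses enolisation and reduction of the hindered ketone and leaves the vinylogous carbonate ester alone at low temperature; attack should come from the α face of the trans-fused cyclopentanone, anti to the axial C1 methyl that is 1,3 to C4, so oxygen ends β (4R).

**Step 11**
Reactants: 16 (1R,4R,5S,6S)-tertiary alcohol
Product: 18 C8-methylated β-keto ester (both C8 epimers), via ammonium enolate 17 (not isolated)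
Conditions: Bu4NF (1.1 equiv), MeI (5 equiv), THF, 0 → 23 °C
Reagents that add atoms: iodomethane, CI; tetrabutylammonium fluoride, CCCC[N+](CCCC)(CCCC)CCCC.[F-] (its cation stays only in 17)
Why: Fluoride cleaves the enol Si–O bond and the free enolate 17 is C-methylated by iodomethane (fluoride-promoted alkylation of a β-keto ester silyl enol ether), which places the future C8 methyl regiospecifically; the new C8 centre is of no consequence.

**Step 12**
Reactants: 18 C8-methylated β-keto ester
Product: 19 C8-methyl ketone (both C8 epimers)
Conditions: LiCl, H2O (2 equiv), DMSO, 150 °C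
Reagents that add atoms: none
Why: Krapcho dealkoxycarbonylation: chloride demethylates the ester by SN2 attack and the β-keto carboxylate loses CO2, leaving an epimeric ketone mixture that converges in the next step.

**Step 13**
Reactants: 19 C8-methyl ketone
Product: 20 (1R,4R,5S,6S)-enone with C7=C8 and C9=O
Conditions: IBX (2-iodoxybenzoic acid, 2 equiv), DMSO, 65 °C
Reagents that add atoms: none
Why: Dehydrogenation of the ketone through its enol by the pentavalent iodine reagent; C10 has no β-hydrogen because C1 is quaternary, so unsaturation can only arise on the C8 side and should settle in the endocyclic, conjugated C7=C8 position.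

**Step 14**
Reactants: 21 4-hydroxybenzoic acid
Product: 22 tert-butyldimethylsilyl 4-(tert-butyldimethylsilyloxy)benzoate
Conditions: t-BuMe2SiCl (2.2 equiv), imidazole, DMF, 23 °C
Reagents that add atoms: tert-butyldimethylsilyl chloride, CC(C)(C)[Si](C)(C)Cl
Why: Exhaustive silylation of the acid and the phenol with the silyl chloride and imidazole.

**Step 15**
Reactants: 22 tert-butyldimethylsilyl 4-(tert-butyldimethylsilyloxy)benzoate
Product: 23 4-(tert-butyldimethylsilyloxy)benzoyl chloride
Conditions: (COCl)2, DMF (cat.), CH2Cl2, 0 → 23 °C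
Reagents that add atoms: oxalyl chloride, ClC(=O)C(Cl)=O
Why: Silyl esters are converted directly into acid chlorides by oxalyl chloride with catalytic DMF (Vilsmeier-type activation) under neutral conditions that leave the aryl silyl ether intact.

**Step 16**
Reactants: 20 (1R,4R,5S,6S)-enone; 23 4-(tert-butyldimethylsilyloxy)benzoyl chloride
Product: 25 bis-silyl ether of the target, via lithium alkoxide 24 (not isolated)
Conditions: LiN(SiMe3)2 (1.05 equiv), THF, −78 °C; then 23 (1.5 equiv), −78 → 0 °C
Reagents that add atoms: none
Why: O-Acylation of a preformed lithium tertiary alkoxide with an aroyl chloride, the standard answer to hindered tertiary alcohols; O–H deprotonation by the amide base should be faster than enolisation at C10, the lithium alkoxide is too weak a base to enolise the enone, and the bulky silyl group on O6 should not migrate.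

**Step 17**
Reactants: 25 bis-silyl ether of the target
Product: 26 target (CNP0153637.1)
Conditions: HF·pyridine, pyridine, THF, 0 → 23 °C
Reagents that add atoms: none
Why: Fluoride-mediated global desilylation of the secondary alkyl silyl ether and the aryl silyl ether under buffered, weakly acidic conditions that should cause neither acyl migration from the tertiary O4 to the freed O6 nor ionisation of the tertiary ester.

**Compound list**
1 | 3-methylcyclopent-2-en-1-one | CC1=CC(=O)CC1 | starting material
2 | 2,3-dibromo-3-methylcyclopentan-1-one (not isolated) | CC1(Br)CCC(=O)C1Br | intermediate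
3 | 2-bromo-3-methylcyclopent-2-en-1-one | CC1=C(Br)C(=O)CC1 | intermediate
4 | 6-bromo-7-methyl-1,4-dioxaspiro[4.4]non-6-ene | CC1=C(Br)C2(CC1)OCCO2 | intermediate
5 | tributyl(vinyl)stannane | C=C[Sn](CCCC)(CCCC)CCCC | starting material
6 | 7-methyl-6-vinyl-1,4-dioxaspiro[4.4]non-6-ene | C=CC1=C(C)CCC12OCCO2 | intermediate
7 | methyl acetoacetate | COC(=O)CC(C)=O | starting material
8 | methyl 2-diazo-3-oxobutanoate | COC(=O)C(=[N+]=[N-])C(C)=O | intermediate
9 | methyl 3-(tert-butyldimethylsilyloxy)-2-diazobut-3-enoate | C=C(O[Si](C)(C)C(C)(C)C)C(=[N+]=[N-])C(=O)OC | intermediate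
10 | methyl (1R,2S)-1-[1-(tert-butyldimethylsilyloxy)ethenyl]-2-(7-methyl-1,4-dioxaspiro[4.4]non-6-en-6-yl)cyclopropane-1-carboxylate, the cis-divinylcyclopropane (not isolated) | C=C(O[Si](C)(C)C(C)(C)C)[C@@]1(C(=O)OC)C[C@H]1C1=C(C)CCC12OCCO2 | intermediate
11 | (1R)-cycloadduct: fused hydroazulene with C5=C6 and C8=C9 double bonds, CO2CH3 on C8, OSi(t-Bu)Me2 on C9, CH3 on C1, ethylene ketal at C4 | COC(=O)C1=C(O[Si](C)(C)C(C)(C)C)C[C@@]2(C)CCC3(OCCO3)C2=CC1 | intermediate
12 | alkylborane of 11 with BH2 on C6 (α) and H on C5 (α) (not isolated) | COC(=O)C1=C(O[Si](C)(C)C(C)(C)C)C[C@@]2(C)CCC3(OCCO3)[C@@H]2[C@@H](B)C1 | intermediate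
13 | (1R,5S,6S)-alcohol: 11 with 5α-H and 6α-OH in place of the C5=C6 alkene | COC(=O)C1=C(O[Si](C)(C)C(C)(C)C)C[C@@]2(C)CCC3(OCCO3)[C@@H]2[C@@H](O)C1 | intermediate
14 | C6 triisopropylsilyl ether of 13 | COC(=O)C1=C(O[Si](C)(C)C(C)(C)C)C[C@@]2(C)CCC3(OCCO3)[C@@H]2[C@@H](O[Si](C(C)C)(C(C)C)C(C)C)C1 | intermediate
15 | (1R,5S,6S)-C4 ketone: 14 with C4=O in place of the ketal | COC(=O)C1=C(O[Si](C)(C)C(C)(C)C)C[C@@]2(C)CCC(=O)[C@@H]2[C@@H](O[Si](C(C)C)(C(C)C)C(C)C)C1 | intermediate
16 | (1R,4R,5S,6S)-tertiary alcohol: 15 with 4α-isopropyl and 4β-OH | COC(=O)C1=C(O[Si](C)(C)C(C)(C)C)C[C@@]2(C)CC[C@@](O)(C(C)C)[C@@H]2[C@@H](O[Si](C(C)C)(C(C)C)C(C)C)C1 | intermediate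
17 | tetrabutylammonium C9 enolate of the β-keto ester from 16 (not isolated) | CCCC[N+](CCCC)(CCCC)CCCC.COC(=O)C1=C([O-])C[C@@]2(C)CC[C@@](O)(C(C)C)[C@@H]2[C@@H](O[Si](C(C)C)(C(C)C)C(C)C)C1 | intermediate
18 | β-keto ester: C9 ketone, C8 bearing CH3 and CO2CH3 (both C8 epimers), otherwise as 16 | COC(=O)C1(C)C(=O)C[C@@]2(C)CC[C@@](O)(C(C)C)[C@@H]2[C@@H](O[Si](C(C)C)(C(C)C)C(C)C)C1 | intermediate
19 | ketone: C9=O, C8 bearing H and CH3 (both C8 epimers), 4β-OH, 4α-isopropyl, 6α-OSi(i-Pr)3 | CC1C(=O)C[C@@]2(C)CC[C@@](O)(C(C)C)[C@@H]2[C@@H](O[Si](C(C)C)(C(C)C)C(C)C)C1 | intermediate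
20 | (1R,4R,5S,6S)-enone: C7=C8 with C8 methyl, C9=O, 4β-OH, 4α-isopropyl, 6α-OSi(i-Pr)3 | CC1=C[C@H](O[Si](C(C)C)(C(C)C)C(C)C)[C@@H]2[C@](C)(CC[C@@]2(O)C(C)C)CC1=O | intermediate
21 | 4-hydroxybenzoic acid | O=C(O)c1ccc(O)cc1 | starting material
22 | tert-butyldimethylsilyl 4-(tert-butyldimethylsilyloxy)benzoate | CC(C)(C)[Si](C)(C)OC(=O)c1ccc(O[Si](C)(C)C(C)(C)C)cc1 | intermediate
23 | 4-(tert-butyldimethylsilyloxy)benzoyl chloride | CC(C)(C)[Si](C)(C)Oc1ccc(cc1)C(Cl)=O | intermediate
24 | lithium C4 alkoxide of 20 (not isolated) | [Li+].CC1=C[C@H](O[Si](C(C)C)(C(C)C)C(C)C)[C@@H]2[C@](C)(CC[C@@]2([O-])C(C)C)CC1=O | intermediate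
25 | (1R,4R,5S,6S)-bis-silyl ether of the target: 20 with O4 carrying the 4-(tert-butyldimethylsilyloxy)benzoyl group | CC1=C[C@H](O[Si](C(C)C)(C(C)C)C(C)C)[C@@H]2[C@](C)(CC[C@@]2(OC(=O)c2ccc(O[Si](C)(C)C(C)(C)C)cc2)C(C)C)CC1=O | intermediate
26 | (3R,3aS,4S,8aR)-4-hydroxy-6,8a-dimethyl-7-oxo-3-(propan-2-yl)-1,2,3,3a,4,7,8,8a-octahydroazulen-3-yl 4-hydroxybenzoate, i.e. (1R,4R,5S,6S)-4β-(4-hydroxybenzoyloxy)-6α-hydroxydauc-7-en-9-one | CC1=C[C@H](O)[C@@H]2[C@](C)(CC[C@@]2(OC(=O)c2ccc(O)cc2)C(C)C)CC1=O | target

**Step count and risks**
Total step count: 17. Longest linear sequence: 13 steps (steps 1–3, 6–13, 16, 17).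

Step 6 (key step). The [3,3] shift of 10 is slowed by the ring methyl that must point at the cyclopropane CH2 in the boat, so the one-flask process may stall at the cyclopropane. At the temperature needed to push it, the carbenoid stage may erode through carbene dimerisation, attack at a ketal oxygen or lower enantioselectivity. The fallback uncouples the two events. Setting out from 6 and 9, the cyclopropanation alone is run cold (Rh2(S-PTAD)4, pentane, −45 °C) and cyclopropane 10 is isolated. The ring expansion is then done as a separate, metal-free thermal Cope rearrangement in refluxing toluene, which comes back to the route at 11. No new compound arises (F0).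

Step 10. The branched organometallic may enolise the β-silyloxy ketone toward C5 (with epimerisation at C5 or β-elimination of the C6 silyloxy group), transfer hydride instead of carbon, or discriminate the two faces poorly. The fallback brings in the isopropyl group in two stages through an sp2 carbon nucleophile that is smaller, less basic and cannot donate hydride. Setting out from 15, CH2=C(CH3)MgBr with CeCl3 in THF at −78 °C should give the 2-propenyl carbinol F1. Hydrogenation of its 1,1-disubstituted alkene with H2 and RhCl(PPh3)3 in benzene, to which the tetrasubstituted enol ether is inert, comes back to the route at 16.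

Step 16. Acylation of the congested lithium alkoxide may be slower than proton transfer from C10 of the enone, which would lead to O-acylation of the cross-conjugated enolate, or the alkoxide may not react at all. The fallback reverses the mode of activation: the alcohol stays neutral and the electrophile is made stronger. Setting out from 20 and 23, AgOSO2CF3 in CH2Cl2 at −78 °C converts 23 into 4-(tert-butyldimethylsilyloxy)benzoyl trifluoromethanesulfonate F2. This acylates 20 in the presence of 2,6-di-tert-butyl-4-methylpyridine and comes back to the route at 25.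

**Further compounds**
F0 | step 6 | none | none
F1 | step 10 | 2-propenyl carbinol: 15 with 4α-(prop-1-en-2-yl) and 4β-OH | COC(=O)C1=C(O[Si](C)(C)C(C)(C)C)C[C@@]2(C)CC[C@@](O)(C(C)=C)[C@@H]2[C@@H](O[Si](C(C)C)(C(C)C)C(C)C)C1
F2 | step 16 | 4-(tert-butyldimethylsilyloxy)benzoyl trifluoromethanesulfonate | CC(C)(C)[Si](C)(C)Oc1ccc(cc1)C(=O)OS(=O)(=O)C(F)(F)F
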